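**Plan**

- Retrosynthesis: first the four O–benzyl bonds (one final hydrogenolysis), then C4a–C4 and O2–C3 of the pyranone, then the diaryl ether bond at C8, then the ring B phenol C–O bond (traced back to C–Br).
- Forward: ring B phenol 5 comes from olivetolic acid by benzylation, bromination and borylation–oxidation; ring A acid 8 comes from 2-bromo-4-hydroxybenzoic acid. A copper-catalysed ether synthesis joins rings A and B, and the pyranone is the last ring to form, fused onto ring A.
- Enabling feature: in acid 9 the free carboxyl carbon (future C1) sits on C8a and C8 already carries the aryloxy group, so C4a–H is the only ortho hydrogen, which is where the C4–C3 arm must be attached. The ring B carboxyl is a benzyl ester flanked by pentyl and benzyloxy.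
- Stereochemistry: the target has no stereocentre and no stereogenic double bond, so nothing has to be controlled.

Key step: step 7

Remark: isocoumarin numbering (C1 carbonyl, O2, C3, C4, C4a, C5 to C8, C8a) is used for ring A and the pyranone; ring B is the olivetolic acid ring. The four numbered starting materials are taken as purchasable.

**Step 1**
Reactants: 1 olivetolic acid (2,4-dihydroxy-6-pentylbenzoic acid)
Product: 2 benzyl 2,4-bis(benzyloxy)-6-pentylbenzoate
Conditions: BnBr (3.5 equiv), K2CO3, DMF, rt then 60 °C
Reagents that add atoms: benzyl bromide, BrCc1ccccc1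
Why: Williamson-type alkylation, in which the carboxylate is benzylated first at room temperature (guarding the resorcylic acid against decarboxylation) and the two phenols follow on warming, the chelated 2-hydroxyl last.

**Step 2**
Reactants: 2 benzyl 2,4-bis(benzyloxy)-6-pentylbenzoate
Product: 3 benzyl 4,6-bis(benzyloxy)-3-bromo-2-pentylbenzoate
Conditions: NBS (1.0 equiv), MeCN, 0 °C to rt, dark
Reagents that add atoms: N-bromosuccinimide, O=C1CCC(=O)N1Br
Why: Electrophilic aromatic bromination should go to C5 of 2 (para to the 2-benzyloxy group, ortho to the 4-benzyloxy group, next to the pentyl chain), the site at which 6-alkylresorcylates are halogenated, rather than to C3 between the two ether groups.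

**Step 3**
Reactants: 3 benzyl 4,6-bis(benzyloxy)-3-bromo-2-pentylbenzoate
Product: 5 benzyl 4,6-bis(benzyloxy)-3-hydroxy-2-pentylbenzoate, via pinacol boronate 4 (not isolated)
Conditions: PdCl2(MeCN)2 (2 mol %), SPhos (8 mol %), HBpin, Et3N, dioxane, 90 °C; then MeOH, THF, aq NaOH, 30% H2O2, 0 °C to rt
Reagents that add atoms: pinacolborane, CC1(C)OBOC1(C)C (boron of 4 only, lost again); hydrogen peroxide, OO (phenol oxygen of 5)
Why: Palladium-catalysed Miyaura-type borylation with a dialkylbiarylphosphine tolerates aryl bromides with two ortho substituents, and oxidative boron-to-oxygen aryl migration then gives the phenol, while the doubly ortho-substituted benzyl ester should survive the brief cold base.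

**Step 4**
Reactants: 6 2-bromo-4-hydroxybenzoic acid
Product: 8 4-(benzyloxy)-2-bromobenzoic acid, via benzyl ester 7 (not isolated)
Conditions: BnBr (2.2 equiv), K2CO3, DMF, 60 °C; then NaOH, MeOH–H2O, 60 °C; aq HCl
Reagents that add atoms: benzyl bromide, BrCc1ccccc1; sodium hydroxide, [Na+].[OH-] (one carboxyl oxygen, after acyl–oxygen cleavage)
Why: Williamson alkylation of phenol and carboxylate followed by saponification of the unhindered benzyl ester, which leaves the aryl benzyl ether and the aryl bromide untouched.

**Step 5**
Reactants: 5 benzyl 4,6-bis(benzyloxy)-3-hydroxy-2-pentylbenzoate; 8 4-(benzyloxy)-2-bromobenzoic acid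
Product: 9 2-[4,6-bis(benzyloxy)-3-[(benzyloxy)carbonyl]-2-pentylphenoxy]-4-(benzyloxy)benzoic acid
Conditions: CuI (10 mol %), picolinic acid (20 mol %), K3PO4 (3 equiv), DMSO, 90 °C; aq HCl work-up
Reagents that add atoms: none
Why: Ullmann diaryl ether synthesis, helped by the ortho carboxylate of 8 (the classical activating effect in 2-halobenzoic acids) and by the picolinic acid ligand, which is suited to phenols with two ortho substituents; the hindered benzyl ester of 5 should not be hydrolysed.

**Step 6**
Reactants: 10 trimethylsulfoxonium iodide; 11 hexanoyl chloride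
Product: 13 1-(dimethyloxosulfanylidene)heptan-2-one, via dimethylsulfoxonium methylide 12 (not isolated)
Conditions: 10 (3 equiv), KOtBu (3 equiv), THF, reflux; then 11 (1 equiv), 0 °C to rt
Reagents that add atoms: none
Why: C-acylation of the Corey–Chaykovsky ylide by the acid chloride, in which a second equivalent of methylide deprotonates the acylsulfoxonium salt to give the stabilised keto ylide.

**Step 7**
Reactants: 9 2-[4,6-bis(benzyloxy)-3-[(benzyloxy)carbonyl]-2-pentylphenoxy]-4-(benzyloxy)benzoic acid; 13 1-(dimethyloxosulfanylidene)heptan-2-one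
Product: 15 benzyl 4,6-bis(benzyloxy)-3-{[6-(benzyloxy)-1-oxo-3-pentyl-1H-isochromen-8-yl]oxy}-2-pentylbenzoate, via keto acid 14 (not isolated)
Conditions: [Cp*RhCl2]2 (4 mol %), AgSbF6 (16 mol %), NaOAc (0.5 equiv), DCE, 100 °C
Reagents that add atoms: none
Why: This is the known carboxylate-directed C–H activation/annulation of benzoic acids with α-acyl sulfoxonium ylides to 3-substituted isocoumarins. The cationic Cp* complex of trivalent rhodium freed by AgSbF6 binds the carboxylate of 9 and, by acetate-assisted concerted metalation–deprotonation, forms a five-membered rhodacycle at C4a; ylide 13 then binds through carbon, loses dimethyl sulfoxide to give a rhodium carbene, and migratory insertion followed by protodemetalation forms C4a–C4 and releases keto acid 14. The pyranone closes when carboxyl oxygen O2 adds to the C3 ketone (6-exo-trig) and the lactol loses water under the Lewis-acidic conditions, giving the 3-pentyl, 4-unsubstituted pattern that the ylide dictates. No stereocentre is created. Only site selectivity is needed, and the substrate secures it: C8 carries the aryloxy group, so C4a–H is the sole hydrogen ortho to the free acid; the ring B carboxyl is an ester with pentyl and benzyloxy in both ortho positions, and ring B has no hydrogen next to the ether oxygen, so neither a second metalation nor a xanthone-type closure can compete.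

**Step 8**
Reactants: 15 benzyl 4,6-bis(benzyloxy)-3-{[6-(benzyloxy)-1-oxo-3-pentyl-1H-isochromen-8-yl]oxy}-2-pentylbenzoate
Product: 16 4,6-dihydroxy-3-[(6-hydroxy-1-oxo-3-pentyl-1H-isochromen-8-yl)oxy]-2-pentylbenzoic acid (CNP0439913.0)
Conditions: H2 (1 atm), 10% Pd/C, EtOAc–THF, rt, stopped when debenzylation is complete; concentrated below 30 °C
Reagents that add atoms: none
Why: Catalytic hydrogenolysis cleaves the three aryl benzyl ethers and the benzyl ester in one neutral operation that spares the decarboxylation-prone resorcylic acid, and the conjugated enol-lactone C3=C4 bond should be reduced more slowly than the benzyl–oxygen bonds.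

**Compound list**

1 | olivetolic acid (2,4-dihydroxy-6-pentylbenzoic acid) | CCCCCc1cc(O)cc(O)c1C(=O)O | starting material
2 | benzyl 2,4-bis(benzyloxy)-6-pentylbenzoate | CCCCCc1cc(OCc2ccccc2)cc(OCc2ccccc2)c1C(=O)OCc1ccccc1 | intermediate
3 | benzyl 4,6-bis(benzyloxy)-3-bromo-2-pentylbenzoate | CCCCCc1c(Br)c(OCc2ccccc2)cc(OCc2ccccc2)c1C(=O)OCc1ccccc1 | intermediate
4 | benzyl 4,6-bis(benzyloxy)-2-pentyl-3-(4,4,5,5-tetramethyl-1,3,2-dioxaborolan-2-yl)benzoate | CCCCCc1c(B2OC(C)(C)C(C)(C)O2)c(OCc2ccccc2)cc(OCc2ccccc2)c1C(=O)OCc1ccccc1 | intermediate (not isolated)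
5 | benzyl 4,6-bis(benzyloxy)-3-hydroxy-2-pentylbenzoate | CCCCCc1c(O)c(OCc2ccccc2)cc(OCc2ccccc2)c1C(=O)OCc1ccccc1 | intermediate
6 | 2-bromo-4-hydroxybenzoic acid | O=C(O)c1ccc(O)cc1Br | starting material
7 | benzyl 4-(benzyloxy)-2-bromobenzoate | O=C(OCc1ccccc1)c1ccc(OCc2ccccc2)cc1Br | intermediate (not isolated)
8 | 4-(benzyloxy)-2-bromobenzoic acid | O=C(O)c1ccc(OCc2ccccc2)cc1Br | intermediate
9 | 2-[4,6-bis(benzyloxy)-3-[(benzyloxy)carbonyl]-2-pentylphenoxy]-4-(benzyloxy)benzoic acid | CCCCCc1c(Oc2cc(OCc3ccccc3)ccc2C(=O)O)c(OCc2ccccc2)cc(OCc2ccccc2)c1C(=O)OCc1ccccc1 | intermediate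
10 | trimethylsulfoxonium iodide | C[S+](C)(C)=O.[I-] | starting material
11 | hexanoyl chloride | CCCCCC(=O)Cl | starting material
12 | dimethylsulfoxonium methylide | C=S(C)(C)=O | intermediate (not isolated)
13 | 1-(dimethyloxosulfanylidene)heptan-2-one | CCCCCC(=O)C=S(C)(C)=O | intermediate
14 | 2-[4,6-bis(benzyloxy)-3-[(benzyloxy)carbonyl]-2-pentylphenoxy]-4-(benzyloxy)-6-(2-oxoheptyl)benzoic acid | CCCCCC(=O)Cc1cc(OCc2ccccc2)cc(Oc2c(OCc3ccccc3)cc(OCc3ccccc3)c(C(=O)OCc3ccccc3)c2CCCCC)c1C(=O)O | intermediate (not isolated)
15 | benzyl 4,6-bis(benzyloxy)-3-{[6-(benzyloxy)-1-oxo-3-pentyl-1H-isochromen-8-yl]oxy}-2-pentylbenzoate | CCCCCc1cc2cc(OCc3ccccc3)cc(Oc3c(OCc4ccccc4)cc(OCc4ccccc4)c(C(=O)OCc4ccccc4)c3CCCCC)c2c(=O)o1 | intermediate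
16 | 4,6-dihydroxy-3-[(6-hydroxy-1-oxo-3-pentyl-1H-isochromen-8-yl)oxy]-2-pentylbenzoic acid | CCCCCc1cc2cc(O)cc(Oc3c(O)cc(O)c(C(=O)O)c3CCCCC)c2c(=O)o1 | target

**Step count and risks**

Total step count: 8. Longest linear sequence: 6 (steps 1, 2, 3, 5, 7, 8).

Steps most likely to fail:

1. Step 7. Metalation at C4a may be slow because the bulky aryloxy group crowds the carboxylate, so that decomposition of the ylide-derived carbene outruns insertion, or the cationic rhodium and silver Lewis acids may strip benzyl ethers at 100 °C. The fallback reverses the order of ring closure and ether formation. It sets out from 8 and 13, which under the same rhodium conditions should give, by way of 4-(benzyloxy)-2-bromo-6-(2-oxoheptyl)benzoic acid F1 (not isolated), the lactone 6-(benzyloxy)-8-bromo-3-pentyl-1H-isochromen-1-one F2; the C–H activation then takes place on a small 2-bromobenzoic acid. Copper-catalysed etherification of F2 (bromide ortho to the lactone carbonyl) with phenol 5 (CuI, picolinic acid, K3PO4, DMSO, 90 °C) comes back to the route at 15.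

2. Step 5. The phenoxide of 5, flanked by pentyl and benzyloxy, may couple slowly, so that protodebromination or decarboxylation of 8 and benzyl transfer from the ester take over. The fallback replaces copper catalysis by nucleophilic aromatic substitution. It sets out from 5, which with 4-(benzyloxy)-2-fluorobenzaldehyde (O=Cc1ccc(OCc2ccccc2)cc1F; K2CO3, DMF, 110 °C) should give 2-[4,6-bis(benzyloxy)-3-[(benzyloxy)carbonyl]-2-pentylphenoxy]-4-(benzyloxy)benzaldehyde F3. Pinnick oxidation (NaClO2, NaH2PO4, 2-methyl-2-butene, tBuOH–H2O) comes back to the route at 9.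

3. Step 8. The C3=C4 bond of the isocoumarin may be hydrogenated to the dihydroisocoumarin before the last benzyl group has gone, and the free resorcylic acid may lose carbon dioxide on isolation. The fallback uses Lewis-acid debenzylation instead of hydrogenation. It sets out from 15, which with BCl3 and pentamethylbenzene in CH2Cl2 at −78 °C (methanol quench at low temperature) should lose all four benzyl groups as benzylpentamethylbenzene and arrive directly at 16; no new compound arises on this way (F0).

**Further compounds**

F1 | step 7 | 4-(benzyloxy)-2-bromo-6-(2-oxoheptyl)benzoic acid | CCCCCC(=O)Cc1cc(OCc2ccccc2)cc(Br)c1C(=O)O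
F2 | step 7 | 6-(benzyloxy)-8-bromo-3-pentyl-1H-isochromen-1-one | CCCCCc1cc2cc(OCc3ccccc3)cc(Br)c2c(=O)o1
F3 | step 5 | 2-[4,6-bis(benzyloxy)-3-[(benzyloxy)carbonyl]-2-pentylphenoxy]-4-(benzyloxy)benzaldehyde | CCCCCc1c(Oc2cc(OCc3ccccc3)ccc2C=O)c(OCc2ccccc2)cc(OCc2ccccc2)c1C(=O)OCc1ccccc1
F0 | step 8 | none | none
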